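**Plan**
- Retrosynthesis cuts O1–C2 and C3–C4 of the pyranone (ring C) together, which maps the isoflavone onto a trans-chalcone epoxide. The enone Cα=Cβ bond is then cut by aldol logic and the C5'–prenyl bond by cross-coupling.
- Forward: the ring A ketone is bis-MOM protected. The ring B bromocatechol aldehyde is methylated at O4, MOM-protected at the other oxygen and prenylated. Claisen–Schmidt condensation and alkaline peroxide epoxidation follow, and ring C, the only ring made, arises last.
- Enabling feature: the C4' methoxy group is para to C1', so the carbon bearing ring B (future C3) ionises easily and accepts the ring A aroyl carbon (C4) by a 1,2-shift. The other epoxide carbon is left as the C2 aldehyde, which the C8a oxygen closes onto.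
- Stereochemistry: the target has no stereocentre. The E-alkene and the racemic trans-epoxide are transient, and both epoxide centres end as sp2 carbons.

Key step: step 7

Assumption: because both epoxide stereocentres are destroyed in step 7, the epoxide is made and used as the racemate (one enantiomer drawn).

**Step 1**
Reactants: 1 2,4-dihydroxy-6-methoxyacetophenone
Product: 2 1-[2-methoxy-4,6-bis(methoxymethoxy)phenyl]ethan-1-one
Conditions: NaH (2.3 equiv), MOMCl (2.5 equiv), DMF, 0 °C → rt
Reagents that add atoms: chloromethyl methyl ether (MOMCl), COCCl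
Why: Williamson-type O-alkylation of both sodium phenoxides; the strong base is chosen because the hydroxyl ortho to the acetyl group is hydrogen-bonded to the carbonyl and resists amine-base conditions.

**Step 2**
Reactants: 3 3-bromo-4,5-dihydroxybenzaldehyde
Product: 4 3-bromo-5-hydroxy-4-methoxybenzaldehyde
Conditions: MeI (1.05 equiv), Li2CO3 (1.2 equiv), DMF, 40 °C
Reagents that add atoms: iodomethane, CI
Why: Regioselective Williamson methylation; the weak base should deprotonate only the more acidic O4–H (para to the formyl group, ortho to bromine), so the monophenoxide is methylated at O4 as in the known 4-O-selective alkylations of protocatechualdehydes.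

**Step 3**
Reactants: 4 3-bromo-5-hydroxy-4-methoxybenzaldehyde
Product: 5 3-bromo-4-methoxy-5-(methoxymethoxy)benzaldehyde
Conditions: MOMCl (1.3 equiv), K2CO3, acetone, rt
Reagents that add atoms: chloromethyl methyl ether (MOMCl), COCCl
Why: Standard MOM protection (Williamson O-alkylation) of the remaining phenol, giving an acetal that tolerates the palladium coupling, the aldol base and alkaline peroxide.

**Step 4**
Reactants: 5 3-bromo-4-methoxy-5-(methoxymethoxy)benzaldehyde; 6 tributyl(3-methylbut-2-enyl)stannane
Product: 7 4-methoxy-3-(methoxymethoxy)-5-(3-methylbut-2-enyl)benzaldehyde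
Conditions: Pd(PPh3)4 (5 mol %), degassed DMF, 100 °C
Reagents that add atoms: none
Why: Migita–Kosugi–Stille coupling; oxidative addition of the aryl bromide to zerovalent palladium, transfer of the allyl group through its tin-bearing carbon and reductive elimination should give the linear prenyl arene, with aldehyde and acetal untouched.

**Step 5**
Reactants: 2 1-[2-methoxy-4,6-bis(methoxymethoxy)phenyl]ethan-1-one; 7 4-methoxy-3-(methoxymethoxy)-5-(3-methylbut-2-enyl)benzaldehyde
Product: 8 (E)-1-[2-methoxy-4,6-bis(methoxymethoxy)phenyl]-3-[4-methoxy-3-(methoxymethoxy)-5-(3-methylbut-2-enyl)phenyl]prop-2-en-1-one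
Conditions: KOH (50 % aq.), EtOH, rt
Reagents that add atoms: none
Why: Claisen–Schmidt condensation of the methyl ketone enolate with the non-enolisable aldehyde, followed by E1cB loss of water, should give the thermodynamically favoured E-enone; MOM acetals and the prenyl group are inert to hydroxide.

**Step 6**
Reactants: 8 (E)-1-[2-methoxy-4,6-bis(methoxymethoxy)phenyl]-3-[4-methoxy-3-(methoxymethoxy)-5-(3-methylbut-2-enyl)phenyl]prop-2-en-1-one
Product: 9 [2-methoxy-4,6-bis(methoxymethoxy)phenyl]{(2S,3R)-3-[4-methoxy-3-(methoxymethoxy)-5-(3-methylbut-2-enyl)phenyl]oxiran-2-yl}methanone, racemic trans-epoxide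
Conditions: 30 % aq. H2O2, 2 M aq. NaOH, MeOH/THF, 0 °C → rt; crude product carried on without acidic silica
Reagents that add atoms: hydrogen peroxide, OO
Why: Weitz–Scheffer epoxidation; conjugate addition of hydroperoxide anion and closure of the enolate onto the O–O bond should give the racemic trans-epoxide (trans because the freely rotating enolate closes with aroyl and aryl groups apart), while the nucleophilic oxidant ignores the electron-rich prenyl alkene.

**Step 7**
Reactants: 9 [2-methoxy-4,6-bis(methoxymethoxy)phenyl]{(2S,3R)-3-[4-methoxy-3-(methoxymethoxy)-5-(3-methylbut-2-enyl)phenyl]oxiran-2-yl}methanone, racemic trans-epoxide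
Product: 12 7-hydroxy-3-[3-hydroxy-4-methoxy-5-(3-methylbut-2-enyl)phenyl]-5-methoxychromen-4-one, via formyl deoxybenzoin 10 (not isolated), via 2-hydroxyisoflavanone 11 (not isolated)
Conditions: BF3·OEt2 (0.3 equiv), CH2Cl2, −20 °C until the epoxide is consumed; then HCl in MeOH (about 1 M, excess), same flask, −20 °C → 45 °C
Reagents that add atoms: none
Why: BF3 binds the oxirane oxygen and the C–O bond at the carbon bearing ring B ionises, the C4' methoxy group para to C1' carrying the charge as a quinoid oxocarbenium; the ring A aroyl group then shifts from the neighbouring carbon to this centre (new C3–C4 bond) and the carbon it leaves becomes the C2 formyl group of 10. The closest known reaction type is the Lewis acid Meinwald-type rearrangement of chalcone epoxides to α-formyl deoxybenzoins by 1,2-acyl shift, followed by the acid cyclodehydration of ortho-hydroxy formyl deoxybenzoins to isoflavones. In methanolic HCl the three MOM acetals are transferred to methanol as dimethoxymethane, the freed C8a hydroxyl adds to the aldehyde in a 6-exo-trig hemiacetal closure (O1–C2, giving 11), and loss of water across C2–C3 gives the pyranone, ring C. No stereocentre survives: both epoxide centres are consumed, and C3 of 10 and C2/C3 of 11 end as sp2 carbons. The selectivity needed is acyl migration ahead of hydride shift and ahead of capture of the cation by the ortho oxygen of ring A (the path to a 3-hydroxyflavanone); the first is the normal preference of chalcone epoxides, and the second is secured because that oxygen stays capped as a weakly nucleophilic MOM acetal in an aprotic medium at low temperature until the shift is over. The prenyl alkene should survive because it is flanked only by the C4' methyl ether, so no phenol can add to it, and it is meta to the cationic side chain.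

**Compound list**
1 | 2,4-dihydroxy-6-methoxyacetophenone | CC(=O)c1c(O)cc(O)cc1OC | starting material
2 | 1-[2-methoxy-4,6-bis(methoxymethoxy)phenyl]ethan-1-one | CC(=O)c1c(OCOC)cc(OCOC)cc1OC | intermediate
3 | 3-bromo-4,5-dihydroxybenzaldehyde | O=Cc1cc(O)c(O)c(Br)c1 | starting material
4 | 3-bromo-5-hydroxy-4-methoxybenzaldehyde | COc1c(O)cc(C=O)cc1Br | intermediate
5 | 3-bromo-4-methoxy-5-(methoxymethoxy)benzaldehyde | COCOc1cc(C=O)cc(Br)c1OC | intermediate
6 | tributyl(3-methylbut-2-enyl)stannane | CCCC[Sn](CCCC)(CCCC)CC=C(C)C | starting material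
7 | 4-methoxy-3-(methoxymethoxy)-5-(3-methylbut-2-enyl)benzaldehyde | COCOc1cc(C=O)cc(CC=C(C)C)c1OC | intermediate
8 | (E)-1-[2-methoxy-4,6-bis(methoxymethoxy)phenyl]-3-[4-methoxy-3-(methoxymethoxy)-5-(3-methylbut-2-enyl)phenyl]prop-2-en-1-one | COCOc1cc(OCOC)c(C(=O)/C=C/c2cc(OCOC)c(OC)c(CC=C(C)C)c2)c(OC)c1 | intermediate
9 | [2-methoxy-4,6-bis(methoxymethoxy)phenyl]{(2S,3R)-3-[4-methoxy-3-(methoxymethoxy)-5-(3-methylbut-2-enyl)phenyl]oxiran-2-yl}methanone, racemic trans-epoxide, one enantiomer drawn | COCOc1cc(OCOC)c(C(=O)[C@H]2O[C@@H]2c3cc(OCOC)c(OC)c(CC=C(C)C)c3)c(OC)c1 | intermediate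
10 | 3-[2-methoxy-4,6-bis(methoxymethoxy)phenyl]-2-[4-methoxy-3-(methoxymethoxy)-5-(3-methylbut-2-enyl)phenyl]-3-oxopropanal (formyl deoxybenzoin; racemic and enolisable, no configuration drawn) | COCOc1cc(OCOC)c(C(=O)C(C=O)c2cc(OCOC)c(OC)c(CC=C(C)C)c2)c(OC)c1 | intermediate (not isolated)
11 | 2,7-dihydroxy-3-[3-hydroxy-4-methoxy-5-(3-methylbut-2-enyl)phenyl]-5-methoxychroman-4-one (hemiacetal, mixture of stereoisomers, no configuration drawn) | COc1c(O)cc(C2C(O)Oc3cc(O)cc(OC)c3C2=O)cc1CC=C(C)C | intermediate (not isolated)
12 | 7-hydroxy-3-[3-hydroxy-4-methoxy-5-(3-methylbut-2-enyl)phenyl]-5-methoxychromen-4-one | COc1c(O)cc(-c2coc3cc(O)cc(OC)c3c2=O)cc1CC=C(C)C | target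

**Step count**
Total: 7 steps. Longest linear sequence: 6 steps (3 → 4 → 5 → 7 → 8 → 9 → 12; steps 2, 3, 4, 5, 6, 7).

**Steps most likely to fail**

Step 7. The ortho acetal oxygen of ring A may trap the benzylic cation before the aroyl group has shifted, or the β-keto aldehyde may lose its formyl group by methanolysis in the acid stage. The fallback replaces the acyl shift by an oxidative 1,2-aryl shift. It sets out from 2 and 5, before the prenyl group is in place, because trivalent thallium would attack the prenyl alkene.
- Claisen–Schmidt condensation of 2 with 5 (KOH, EtOH, rt) should give the bromochalcone (E)-3-[3-bromo-4-methoxy-5-(methoxymethoxy)phenyl]-1-[2-methoxy-4,6-bis(methoxymethoxy)phenyl]prop-2-en-1-one F1.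
- Tl(NO3)3·3H2O in MeOH/HC(OMe)3 at rt should move ring B to the α-carbon and give the keto acetal 2-[3-bromo-4-methoxy-5-(methoxymethoxy)phenyl]-3,3-dimethoxy-1-[2-methoxy-4,6-bis(methoxymethoxy)phenyl]propan-1-one F2.
- Stille coupling of F2 with 6 (Pd(PPh3)4, DMF, 100 °C) should give 3,3-dimethoxy-1-[2-methoxy-4,6-bis(methoxymethoxy)phenyl]-2-[4-methoxy-3-(methoxymethoxy)-5-(3-methylbut-2-enyl)phenyl]propan-1-one F3.
- HCl in MeOH at 45 °C should then remove the three MOM groups and close the pyranone, so the fallback comes back to the route at the target 12.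

Step 4. Allyl transposition during transfer from tin may give the 1,1-dimethylallyl isomer, or oxidative addition to the ortho-methoxy bromide may be slow enough that the stannane is lost by protodestannylation. The fallback reverses the polarity of the prenylation and sets out from 5.
- Acetalisation (HC(OMe)3, catalytic pyridinium p-toluenesulfonate, MeOH, rt) should give 1-bromo-5-(dimethoxymethyl)-2-methoxy-3-(methoxymethoxy)benzene F4.
- Bromine–lithium exchange (n-BuLi, THF, −78 °C), transmetalation with CuBr·SMe2 and alkylation with 1-bromo-3-methylbut-2-ene at its primary carbon should give 5-(dimethoxymethyl)-2-methoxy-1-(methoxymethoxy)-3-(3-methylbut-2-enyl)benzene F5.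
- Brief hydrolysis with aqueous oxalic acid in THF at rt, which should spare the aryl MOM ether, returns to the route at 7.

Step 2. Regiocontrol may be lost, with methylation on the other catechol oxygen or on both. The fallback inverts the order of the two O-alkylations and switches from acidity control to nucleophilicity control. It sets out from 3.
- The dianion (NaH, 2.2 equiv, DMSO, rt) is treated with one equivalent of MOMCl. The more basic and less hindered phenoxide meta to the formyl group should react, giving 3-bromo-4-hydroxy-5-(methoxymethoxy)benzaldehyde F6.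
- Methylation of the remaining phenol (MeI, K2CO3, DMF, rt) then gives 5, where the fallback rejoins the route, bypassing 4.

**Further compounds**
F1 | step 7 | (E)-3-[3-bromo-4-methoxy-5-(methoxymethoxy)phenyl]-1-[2-methoxy-4,6-bis(methoxymethoxy)phenyl]prop-2-en-1-one | COCOc1cc(OCOC)c(C(=O)/C=C/c2cc(OCOC)c(OC)c(Br)c2)c(OC)c1
F2 | step 7 | 2-[3-bromo-4-methoxy-5-(methoxymethoxy)phenyl]-3,3-dimethoxy-1-[2-methoxy-4,6-bis(methoxymethoxy)phenyl]propan-1-one (racemic) | COCOc1cc(OCOC)c(C(=O)C(C(OC)OC)c2cc(OCOC)c(OC)c(Br)c2)c(OC)c1
F3 | step 7 | 3,3-dimethoxy-1-[2-methoxy-4,6-bis(methoxymethoxy)phenyl]-2-[4-methoxy-3-(methoxymethoxy)-5-(3-methylbut-2-enyl)phenyl]propan-1-one (racemic) | COCOc1cc(OCOC)c(C(=O)C(C(OC)OC)c2cc(OCOC)c(OC)c(CC=C(C)C)c2)c(OC)c1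
F4 | step 4 | 1-bromo-5-(dimethoxymethyl)-2-methoxy-3-(methoxymethoxy)benzene | COCOc1cc(C(OC)OC)cc(Br)c1OC
F5 | step 4 | 5-(dimethoxymethyl)-2-methoxy-1-(methoxymethoxy)-3-(3-methylbut-2-enyl)benzene | COCOc1cc(C(OC)OC)cc(CC=C(C)C)c1OC
F6 | step 2 | 3-bromo-4-hydroxy-5-(methoxymethoxy)benzaldehyde | COCOc1cc(C=O)cc(Br)c1O
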